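**Plan**

- Numbering used throughout: C1 vinylic methyl, C2=C3 enone alkene, C4 carbinol, C5 ring-fusion CH, C6 quaternary carbon, C7/C8 cyclopentane CH2, C9 ester carbon, C10 CH2, C11 ketone. The target is (4S,5S,6R,9R) in this numbering.
- Retrosynthetic cuts, in order: the C9–O aroyl bond, the C9–isopropyl bond, C2=C3 with the C1–C2 methyl bond, C4–OH/C5–H back to a C4=C5 alkene, and last C5–C6 together with C3–C4.
- Enabling feature: the cyclopentane C5–C6–C7–C8–C9 shares the C5–C6 bond with the seven-membered ring C2–C3–C4–C5–C6–C10–C11, and the oxygenated C11 lies between C10 and the C2–C3 unit. This is the pattern left when an alkyne (C4≡C5, tethered through C9–C8–C7) adds to an alkenylcyclopropane with C6=C10 as the alkene and C11 (oxygen-bearing), C2, C3 as the ring carbons.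
- Forward order: a linear ketal-tethered alkyne/siloxy-alkenylcyclopropane is built from pent-4-ynoic acid; one rhodium-catalysed [5+2] cycloaddition closes both rings; then the C1 methyl, C4–OH/C5–H, C9 isopropyl and ester, and C2=C3 are installed.
- Stereochemistry: C6 from the chiral rhodium–BINAP catalyst; C4 and C5 from syn hydroboration on the face opposite the C6 methyl; C9 from organocerium addition on the face opposite the C6 methyl.

Key step: step 8

Assumption: the sense of induction of [Rh(BINAP)]+ at a trisubstituted alkene terminus cannot be predicted with confidence; the BINAP antipode used is whichever correlation shows to be the one leading to the (6R) series.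

**Route**

Step 1
Reactants: 1 pent-4-ynoic acid
Product: 2 N-methoxy-N-methylpent-4-ynamide
Conditions: MeNH(OMe)·HCl, EDC·HCl, N-methylmorpholine, CH2Cl2, 0 °C → rt
Reagents that add atoms: N,O-dimethylhydroxylamine hydrochloride, CNOC.Cl
Why: Carbodiimide-mediated amide coupling gives the Weinreb amide, with the terminal alkyne as a spectator.

Step 2
Reactants: 2 N-methoxy-N-methylpent-4-ynamide; 3 ethynyltrimethylsilane
Product: 5 1-(trimethylsilyl)hepta-1,6-diyn-3-one, via lithium (trimethylsilyl)acetylide 4 (not isolated)
Conditions: 3, n-BuLi, THF, −78 °C; then 2, −78 → −20 °C; cold 1 M aq. HCl quench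
Reagents that add atoms: none
Why: Weinreb ketone synthesis: the chelated tetrahedral adduct prevents a second addition, and the acidic quench keeps the released amine from adding to the ynone.

Step 3
Reactants: 5 1-(trimethylsilyl)hepta-1,6-diyn-3-one
Product: 6 2-(but-3-yn-1-yl)-2-[(trimethylsilyl)ethynyl]-1,3-dioxolane
Conditions: Me3SiOCH2CH2OSiMe3, TMSOTf (cat.), CH2Cl2, −78 → −20 °C; pyridine quench
Reagents that add atoms: 1,2-bis(trimethylsilyloxy)ethane, C[Si](C)(C)OCCO[Si](C)(C)C
Why: Noyori ketalisation proceeds at low temperature under aprotic conditions, which avoids conjugate addition of the diol to the ynone.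

Step 4
Reactants: 6 2-(but-3-yn-1-yl)-2-[(trimethylsilyl)ethynyl]-1,3-dioxolane
Product: 8 (3E)-4-methyl-6-{2-[(trimethylsilyl)ethynyl]-1,3-dioxolan-2-yl}hex-3-en-2-one, via alkenyldimethylalane 7 (not isolated)
Conditions: AlMe3, Cp2ZrCl2 (0.5 equiv), CH2Cl2, 0 °C; then AcCl, Pd(PPh3)4 (cat.), THF, 0 °C → rt
Reagents that add atoms: trimethylaluminium, C[Al](C)C; acetyl chloride, CC(=O)Cl
Why: Negishi zirconium-catalysed carboalumination adds methyl and aluminium syn to the terminal alkyne only (methyl to the internal carbon, silylalkyne untouched), and palladium-catalysed acylation of the alkenylalane with retention gives the E enone.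

Step 5
Reactants: 8 (3E)-4-methyl-6-{2-[(trimethylsilyl)ethynyl]-1,3-dioxolan-2-yl}hex-3-en-2-one
Product: 10 (3E)-2-(tert-butyldimethylsilyloxy)-4-methyl-6-{2-[(trimethylsilyl)ethynyl]-1,3-dioxolan-2-yl}hexa-1,3-diene, via lithium dienolate 9 (not isolated)
Conditions: LiN(iPr)2, THF, −78 °C; then TBSCl, DMPU, −78 → 0 °C
Reagents that add atoms: tert-butyldimethylsilyl chloride, CC(C)(C)[Si](C)(C)Cl
Why: Kinetic deprotonation of the acetyl methyl gives the cross-conjugated dienolate, and O-silylation gives the 2-siloxy diene with the alkene geometry unchanged.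

Step 6
Reactants: 10 (3E)-2-(tert-butyldimethylsilyloxy)-4-methyl-6-{2-[(trimethylsilyl)ethynyl]-1,3-dioxolan-2-yl}hexa-1,3-diene
Product: 11 tert-butyl{1-[(1E)-2-methyl-4-{2-[(trimethylsilyl)ethynyl]-1,3-dioxolan-2-yl}but-1-en-1-yl]cyclopropoxy}dimethylsilane
Conditions: Et2Zn, CH2I2, CH2Cl2, 0 °C → rt
Reagents that add atoms: diiodomethane, ICI
Why: Simmons–Smith cyclopropanation (Furukawa modification) is selective for the electron-rich, unhindered silyl enol ether double bond over the trisubstituted alkene and the silylalkyne.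

Step 7
Reactants: 11 tert-butyl{1-[(1E)-2-methyl-4-{2-[(trimethylsilyl)ethynyl]-1,3-dioxolan-2-yl}but-1-en-1-yl]cyclopropoxy}dimethylsilane
Product: 12 tert-butyl{1-[(1E)-4-(2-ethynyl-1,3-dioxolan-2-yl)-2-methylbut-1-en-1-yl]cyclopropoxy}dimethylsilane
Conditions: K2CO3 (cat.), MeOH, rt
Reagents that add atoms: none
Why: Carbonate-catalysed methanolysis cleaves only the alkynyl C–Si bond, since the tertiary cyclopropyl TBS ether and the ketal are stable to these conditions.

Step 8
Reactants: 12 tert-butyl{1-[(1E)-4-(2-ethynyl-1,3-dioxolan-2-yl)-2-methylbut-1-en-1-yl]cyclopropoxy}dimethylsilane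
Product: 13 (6R)-bicyclic dienyl silyl ether (fused five/seven ring system with C4=C5 and C10=C11 double bonds, OTBS on C11, methyl on quaternary C6, spiro-1,3-dioxolane at C9)
Conditions: [Rh(BINAP)]SbF6 (5–10 mol %, the enantiomer that delivers (6R)-13), ClCH2CH2Cl, 25 → 60 °C
Reagents that add atoms: none
Why: Cationic monovalent rhodium binds alkyne and alkenylcyclopropane, strain-driven cleavage of a cyclopropane C–C bond gives a σ-alkyl/π-allyl trivalent rhodium intermediate, and alkyne insertion followed by reductive elimination releases the bicyclic diene with the oxygen left as the C10=C11 silyl enol ether. The closest known reaction type is the rhodium-catalysed intramolecular [5+2] cycloaddition of alkyne-tethered vinylcyclopropanes, including its enantioselective [Rh(BINAP)]+ variant and cases in which a trisubstituted alkenylcyclopropane delivers an angular-methyl quaternary ring-fusion carbon. The five-membered ring closes in the exo sense through the three-atom ketal tether when C5 bonds to C6, and the seven-membered ring closes by the [5+2] union itself when C4 bonds to the cyclopropane methylene that becomes C3. The only new stereocentre, quaternary C6, is set by the chiral diphosphine, which must distinguish the enantiotopic faces of the trisubstituted alkene because the ketal tether is achiral. The step needs cyclisation to outrun alkyne oligomerisation and needs unambiguous ring opening: the gem-dialkoxy tether carbon favours the reactive conformation, and the siloxy-bearing cyclopropane carbon has two equivalent methylenes and a donor substituent that eases cleavage.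

Step 9
Reactants: 13 (6R)-bicyclic dienyl silyl ether
Product: 14 (6R)-C11 ketone (C4=C5 alkene and C9 dioxolane retained)
Conditions: TBAF, AcOH, THF, 0 °C
Reagents that add atoms: none
Why: Buffered fluoride cleaves the enol O–Si bond and protonation gives the ketone, while the acid-labile dioxolane is untouched.

Step 10
Reactants: 14 (6R)-C11 ketone
Product: 16 C2-methyl C11 ketone (both C2 epimers), via lithium enolate 15 (not isolated)
Conditions: LiN(iPr)2, THF, −78 °C; then MeI, −78 → −30 °C
Reagents that add atoms: iodomethane, CI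
Why: Kinetic enolate alkylation occurs at C2 because the C10 protons are neopentyl to quaternary C6, and the C2 configuration is immaterial because C2 later becomes sp2.

Step 11
Reactants: 16 C2-methyl C11 ketone
Product: 17 C11 alcohol (epimers at C2 and C11)
Conditions: NaBH4, MeOH, 0 °C
Reagents that add atoms: none
Why: Borohydride reduction masks C11 as a carbinol of immaterial configuration, so that borane and the isopropyl nucleophile can be used later.

Step 12
Reactants: 17 C11 alcohol
Product: 19 C11 benzyl ether, via sodium alkoxide 18 (not isolated)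
Conditions: NaH, THF/DMF, 0 °C; then BnBr, tetrabutylammonium iodide (cat.), rt
Reagents that add atoms: benzyl bromide, BrCc1ccccc1
Why: Williamson etherification installs a benzyl ether that withstands borane, mild acid, organocerium and acylation conditions and is removable by hydrogenolysis.

Step 13
Reactants: 19 C11 benzyl ether
Product: 21 C4 alcohol (C4–OH and C5–H both on the face opposite the C6 methyl; trans ring fusion), via C4 alkylborane 20 (not isolated)
Conditions: BH3·THF, THF, 0 °C → rt; then aq. NaOH, H2O2, 0 °C → rt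
Reagents that add atoms: hydrogen peroxide, OO
Why: Brown hydroboration–oxidation places boron on the less substituted C4 and hydrogen on C5 in a syn addition from the face opposite the axial C6 methyl (as with steroidal Δ5 alkenes), so the C5 and C4 centres are set together and oxidation retains the C4 configuration.

Step 14
Reactants: 21 C4 alcohol
Product: 22 C4 tert-butyldimethylsilyl ether
Conditions: TBSOTf, 2,6-lutidine, CH2Cl2, −78 → 0 °C
Reagents that add atoms: tert-butyldimethylsilyl trifluoromethanesulfonate, CC(C)(C)[Si](C)(C)OS(=O)(=O)C(F)(F)F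
Why: Silyl triflate silylation protects the hindered C4 hydroxyl before the C9 carbonyl is unveiled, and the ketal is stable to the buffered triflate.

Step 15
Reactants: 22 C4 tert-butyldimethylsilyl ether
Product: 23 C9 ketone (C5–H retained alpha to the new carbonyl)
Conditions: PPTS, acetone/H2O (9:1), 50 °C
Reagents that add atoms: water, O
Why: Mild acid-catalysed ketal hydrolysis frees the C9 ketone, and the hindered secondary silyl ether and the benzyl ether tolerate PPTS.

Step 16
Reactants: 23 C9 ketone
Product: 24 C9 tertiary alcohol (isopropyl syn to C5–H, hydroxyl syn to the C6 methyl)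
Conditions: iPrMgCl, CeCl3 (dried), THF, −78 °C; then 23, −78 → −40 °C; aq. NH4Cl
Reagents that add atoms: isopropylmagnesium chloride, CC(C)[Mg]Cl
Why: Organocerium addition (Imamoto conditions) suppresses enolisation and beta-hydride reduction, and the nucleophile should attack the cyclopentanone face opposite the pseudoaxial C6 methyl.

Step 17
Reactants: 25 4-hydroxybenzoic acid
Product: 27 4-(tert-butyldimethylsilyloxy)benzoic acid, via bis-silylated acid 26 (not isolated)
Conditions: TBSCl (2.3 equiv), imidazole, DMF, rt; then AcOH/THF/H2O, rt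
Reagents that add atoms: tert-butyldimethylsilyl chloride, CC(C)(C)[Si](C)(C)Cl
Why: Silylation of both hydroxyls followed by selective hydrolysis of the labile silyl ester leaves the aryl silyl ether.

Step 18
Reactants: 27 4-(tert-butyldimethylsilyloxy)benzoic acid
Product: 28 4-(tert-butyldimethylsilyloxy)benzoyl chloride
Conditions: (COCl)2, DMF (cat.), CH2Cl2, 0 °C → rt
Reagents that add atoms: oxalyl chloride, ClC(=O)C(=O)Cl
Why: Vilsmeier-type activation with oxalyl chloride and catalytic DMF gives the acid chloride.

Step 19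
Reactants: 24 C9 tertiary alcohol; 28 4-(tert-butyldimethylsilyloxy)benzoyl chloride
Product: 30 C9 4-(tert-butyldimethylsilyloxy)benzoate, via lithium alkoxide 29 (not isolated)
Conditions: n-BuLi, THF, −78 °C; then 28, −78 °C → rt
Reagents that add atoms: none
Why: O-Acylation of the preformed lithium alkoxide with the acid chloride compensates for the low nucleophilicity of the hindered tertiary alcohol.

Step 20
Reactants: 30 C9 4-(tert-butyldimethylsilyloxy)benzoate
Product: 31 C11 alcohol (benzyl ether removed)
Conditions: H2 (1 atm), Pd/C, EtOAc, rt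
Reagents that add atoms: none
Why: Hydrogenolysis of the benzyl ether over palladium on carbon proceeds without alkenes present, and the silyl ethers and the aryl ester are unaffected in ethyl acetate.

Step 21
Reactants: 31 C11 alcohol
Product: 33 bis-silylated enone (C11 ketone, C2=C3 alkene with C2 methyl), via C11 ketone 32 (not isolated)
Conditions: IBX (4 equiv), DMSO/fluorobenzene (1:2), 65 → 80 °C
Reagents that add atoms: none
Why: IBX oxidises the carbinol to the ketone and then dehydrogenates it (IBX dehydrogenation); because C6 is quaternary, only the C2–C3 bond can be desaturated.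

Step 22
Reactants: 33 bis-silylated enone
Product: 34 target, (4S,5S,6R,9R)-hydroxy enone 4-hydroxybenzoate
Conditions: HF·pyridine, pyridine, THF, 0 °C → rt
Reagents that add atoms: none
Why: Fluoride cleaves the alkyl and aryl silyl ethers under mildly acidic conditions that disfavour acyl migration from the C9 oxygen to the C4 oxygen.

**Compound list**

1 | pent-4-ynoic acid | C#CCCC(=O)O | starting material
2 | N-methoxy-N-methylpent-4-ynamide | C#CCCC(=O)N(C)OC | intermediate
3 | ethynyltrimethylsilane | C#C[Si](C)(C)C | starting material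
4 | lithium (trimethylsilyl)acetylide (formed in the flask) | [Li]C#C[Si](C)(C)C | intermediate
5 | 1-(trimethylsilyl)hepta-1,6-diyn-3-one | C#CCCC(=O)C#C[Si](C)(C)C | intermediate
6 | 2-(but-3-yn-1-yl)-2-[(trimethylsilyl)ethynyl]-1,3-dioxolane | C#CCCC1(OCCO1)C#C[Si](C)(C)C | intermediate
7 | dimethyl{(1E)-2-methyl-4-[2-((trimethylsilyl)ethynyl)-1,3-dioxolan-2-yl]but-1-en-1-yl}alane (formed in the flask) | C[Al](C)/C=C(\C)CCC1(OCCO1)C#C[Si](C)(C)C | intermediate
8 | (3E)-4-methyl-6-{2-[(trimethylsilyl)ethynyl]-1,3-dioxolan-2-yl}hex-3-en-2-one | CC(=O)/C=C(\C)CCC1(OCCO1)C#C[Si](C)(C)C | intermediate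
9 | lithium (3E)-dienolate of 8 (formed in the flask) | [Li]OC(=C)/C=C(\C)CCC1(OCCO1)C#C[Si](C)(C)C | intermediate
10 | (3E)-2-(tert-butyldimethylsilyloxy)-4-methyl-6-{2-[(trimethylsilyl)ethynyl]-1,3-dioxolan-2-yl}hexa-1,3-diene | C=C(O[Si](C)(C)C(C)(C)C)/C=C(\C)CCC1(OCCO1)C#C[Si](C)(C)C | intermediate
11 | tert-butyl{1-[(1E)-2-methyl-4-{2-[(trimethylsilyl)ethynyl]-1,3-dioxolan-2-yl}but-1-en-1-yl]cyclopropoxy}dimethylsilane | C[Si](C)(C)C#CC1(OCCO1)CC/C(C)=C/C1(O[Si](C)(C)C(C)(C)C)CC1 | intermediate
12 | tert-butyl{1-[(1E)-4-(2-ethynyl-1,3-dioxolan-2-yl)-2-methylbut-1-en-1-yl]cyclopropoxy}dimethylsilane | C#CC1(OCCO1)CC/C(C)=C/C1(O[Si](C)(C)C(C)(C)C)CC1 | intermediate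
13 | (6R)-bicyclic dienyl silyl ether: C4=C5 and C10=C11 alkenes, C11–OTBS, C6 methyl, C9 spiro-dioxolane | C1CC=C2C3(OCCO3)CC[C@]2(C)C=C1O[Si](C)(C)C(C)(C)C | intermediate
14 | (6R)-C11 ketone with C4=C5 alkene and C9 spiro-dioxolane | O=C1CCC=C2C3(OCCO3)CC[C@]2(C)C1 | intermediate
15 | lithium enolate of 14 toward C2 (formed in the flask) | [Li]OC1=CCC=C2C3(OCCO3)CC[C@]2(C)C1 | intermediate
16 | (6R)-C2-methyl C11 ketone, C2 epimers | CC1CC=C2C3(OCCO3)CC[C@]2(C)CC1=O | intermediate
17 | (6R)-C2-methyl C11 alcohol, C2 and C11 epimers | CC1CC=C2C3(OCCO3)CC[C@]2(C)CC1O | intermediate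
18 | sodium alkoxide of 17 (formed in the flask) | CC1CC=C2C3(OCCO3)CC[C@]2(C)CC1O[Na] | intermediate
19 | (6R)-C11 benzyl ether, C2 and C11 epimers | CC1CC=C2C3(OCCO3)CC[C@]2(C)CC1OCc1ccccc1 | intermediate
20 | C4 monoalkylborane, boron and C5–H anti to the C6 methyl (formed in the flask) | CC1C[C@H](B)[C@@H]2[C@](C)(CCC23OCCO3)CC1OCc1ccccc1 | intermediate
21 | C4 alcohol, C4–OH and C5–H anti to the C6 methyl, C9 dioxolane, C11–OBn | CC1C[C@H](O)[C@@H]2[C@](C)(CCC23OCCO3)CC1OCc1ccccc1 | intermediate
22 | C4 TBS ether of 21 | CC1C[C@H](O[Si](C)(C)C(C)(C)C)[C@@H]2[C@](C)(CCC23OCCO3)CC1OCc1ccccc1 | intermediate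
23 | C9 ketone, C4–OTBS, C11–OBn, trans-fused | CC1C[C@H](O[Si](C)(C)C(C)(C)C)[C@@H]2[C@](C)(CCC2=O)CC1OCc1ccccc1 | intermediate
24 | C9 tertiary alcohol, isopropyl syn to C5–H, OH syn to C6 methyl | CC1C[C@H](O[Si](C)(C)C(C)(C)C)[C@@H]2[C@](C)(CC[C@@]2(O)C(C)C)CC1OCc1ccccc1 | intermediate
25 | 4-hydroxybenzoic acid | OC(=O)c1ccc(O)cc1 | starting material
26 | tert-butyldimethylsilyl 4-(tert-butyldimethylsilyloxy)benzoate (formed in the flask) | CC(C)(C)[Si](C)(C)OC(=O)c1ccc(O[Si](C)(C)C(C)(C)C)cc1 | intermediate
27 | 4-(tert-butyldimethylsilyloxy)benzoic acid | OC(=O)c1ccc(O[Si](C)(C)C(C)(C)C)cc1 | intermediate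
28 | 4-(tert-butyldimethylsilyloxy)benzoyl chloride | ClC(=O)c1ccc(O[Si](C)(C)C(C)(C)C)cc1 | intermediate
29 | lithium alkoxide of 24 (formed in the flask) | CC1C[C@H](O[Si](C)(C)C(C)(C)C)[C@@H]2[C@](C)(CC[C@@]2(O[Li])C(C)C)CC1OCc1ccccc1 | intermediate
30 | C9 4-(tert-butyldimethylsilyloxy)benzoate, C4–OTBS, C11–OBn | CC1C[C@H](O[Si](C)(C)C(C)(C)C)[C@@H]2[C@](C)(CC[C@@]2(OC(=O)c2ccc(O[Si](C)(C)C(C)(C)C)cc2)C(C)C)CC1OCc1ccccc1 | intermediate
31 | C11 alcohol of 30 (benzyl removed), C2 and C11 epimers | CC1C[C@H](O[Si](C)(C)C(C)(C)C)[C@@H]2[C@](C)(CC[C@@]2(OC(=O)c2ccc(O[Si](C)(C)C(C)(C)C)cc2)C(C)C)CC1O | intermediate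
32 | C11 ketone, C2 epimers (formed in the flask) | CC1C[C@H](O[Si](C)(C)C(C)(C)C)[C@@H]2[C@](C)(CC[C@@]2(OC(=O)c2ccc(O[Si](C)(C)C(C)(C)C)cc2)C(C)C)CC1=O | intermediate
33 | bis-TBS enone: C11 ketone, C2=C3, C4–OTBS, aryl OTBS | CC1=C[C@H](O[Si](C)(C)C(C)(C)C)[C@@H]2[C@](C)(CC[C@@]2(OC(=O)c2ccc(O[Si](C)(C)C(C)(C)C)cc2)C(C)C)CC1=O | intermediate
34 | target, (4S,5S,6R,9R) in the plan numbering | CC1=C[C@H](O)[C@@H]2[C@](C)(CC[C@@]2(OC(=O)c2ccc(O)cc2)C(C)C)CC1=O | target

**Step count**

Total: 22 steps. Longest linear sequence: 20 steps (steps 1–16 and 19–22); steps 17–18 prepare the acyl donor.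

**Steps most likely to fail**

Step 8. The risk is weak enantioface discrimination, or slow cyclisation, at the fully substituted alkene terminus under the bulky chiral catalyst. Fallback: from 12, run the same cycloaddition with the achiral and more reactive [Rh(CO)2Cl]2 (ClCH2CH2Cl, 60–80 °C). This should give racemic cycloadduct, that is 13 together with the (6S)-dienyl silyl ether F1. Desilylation of the mixture with TBAF/AcOH gives 14 together with the (6S)-ketone F2. The enantiomers are then separated by preparative chromatography on a chiral stationary phase, and the (6R) fraction is 14, which re-enters the route at step 10.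

Step 16. The risk is enolisation of the hindered alpha-branched cyclopentanone (with erosion of the C5 configuration), beta-hydride reduction by the secondary organometallic, or incomplete facial control because the C4 silyloxy group sits near the face to be attacked. Fallback: from 23, add the smaller sp2 nucleophile CH2=C(CH3)MgBr/CeCl3 (THF, −78 °C), which cannot deliver a beta-hydride, to give the isopropenyl carbinol F3. Hydrogenation of its 1,1-disubstituted alkene with H2 and RhCl(PPh3)3 (benzene/EtOH), which leaves the benzyl ether intact, then gives 24.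

Step 19. The risk is slow O-acylation of the congested tertiary alkoxide, which gives silyl migration from the C4 oxygen time to compete or returns the alcohol. Fallback: from 24, generate the alkoxide 29 and trap it with the small electrophile 1,1'-carbonyldiimidazole to give the C9 imidazole-1-carboxylate F4. The aryl–carbonyl bond is then formed instead of the O–acyl bond by adding [4-(tert-butyldimethylsilyloxy)phenyl]magnesium bromide F5, prepared from (4-bromophenoxy)(tert-butyl)dimethylsilane and Mg in THF, at −78 → 0 °C (ester synthesis from alkyl imidazolecarboxylates and Grignard reagents). The product is 30.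

**Further compounds**

F1 | step 8 | (6S)-bicyclic dienyl silyl ether, enantiomer of 13 | C1CC=C2C3(OCCO3)CC[C@@]2(C)C=C1O[Si](C)(C)C(C)(C)C
F2 | step 8 | (6S)-C11 ketone, enantiomer of 14 | O=C1CCC=C2C3(OCCO3)CC[C@@]2(C)C1
F3 | step 16 | C9 isopropenyl carbinol (isopropenyl in place of isopropyl in 24) | CC1C[C@H](O[Si](C)(C)C(C)(C)C)[C@@H]2[C@](C)(CC[C@@]2(O)C(C)=C)CC1OCc1ccccc1
F4 | step 19 | C9 imidazole-1-carboxylate of 24 | CC1C[C@H](O[Si](C)(C)C(C)(C)C)[C@@H]2[C@](C)(CC[C@@]2(OC(=O)n2ccnc2)C(C)C)CC1OCc1ccccc1
F5 | step 19 | [4-(tert-butyldimethylsilyloxy)phenyl]magnesium bromide | Br[Mg]c1ccc(O[Si](C)(C)C(C)(C)C)cc1
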